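**Plan**
The target is a 6,8''-linked biflavone. The retrosynthesis first cuts the biaryl bond between C6 of the genkwanin half and C8 of the acacetin half, then in each half the O1–C2 and C2–C3 bonds of ring C, back to a hydroxyacetophenone and an aroyl chloride.
Enabling feature: both carbons of the biaryl bond are CH positions of phloroglucinol-type rings A, each ortho to a phenolic oxygen (O5 of the genkwanin half, O7 of the acacetin half). One silicon atom bridging these two oxygens puts the carbons in reach of a seven-membered ring, so the two C–H bonds can be joined at an anode with loss of H2 only.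
Forward: ring C of each half by diketone formation and cyclodehydration (steps 1 and 2), O–Si–O tether (step 3), anodic biaryl closure (step 4), removal of silicon by fluoride (step 5), and removal by BCl3 of the benzyl group and of the 5-O-methyl helper that steers the coupling to C8 (step 6).
Stereochemistry: there is no stereocentre; the hindered biaryl axis is formed without control.

Key step: step 4

Assumption: the SMILES gives no configuration for the biaryl axis, so the racemic compound is taken as the target.

**Route**

Step 1
Reactants: 1 2',6'-dihydroxy-4'-methoxyacetophenone; 2 4-(benzyloxy)benzoyl chloride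
Product: 4 4'-O-benzylgenkwanin, via 1,3-diketone 3 (not isolated)
Conditions: LiHMDS (4 equiv), THF, −78 °C to rt; then AcOH, H2SO4 (cat.), 95 °C
Reagents that add atoms: none
Why: Acylation of the lithium polyanion of 1 at the enolate carbon (Claisen-type, giving the Baker–Venkataraman diketone directly) and acid cyclodehydration through either of the two equivalent ortho hydroxyls should close ring C to the 5-hydroxy-7-methoxyflavone, the benzyl ether standing the short treatment with dilute acid.

Step 2
Reactants: 5 2',4'-dihydroxy-6'-methoxyacetophenone; 6 4-methoxybenzoyl chloride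
Product: 8 5-O-methylacacetin, via 1,3-diketone 7 (not isolated)
Conditions: LiHMDS (4 equiv), THF, −78 °C to rt; then AcOH, H2SO4 (cat.), 95 °C
Reagents that add atoms: none
Why: The same polyanion acylation and cyclodehydration should work without protection of the 4'-hydroxyl, and as only one hydroxyl is ortho to the ketone, ring C can close in one direction only, which places the methoxy group at C5 and the free hydroxyl at C7.

Step 3
Reactants: 4 4'-O-benzylgenkwanin; 8 5-O-methylacacetin
Product: 10 mixed bis(aryloxy)di-tert-butylsilane (Si on O5 of 4 and on O7 of 8), via silyl triflate 9 (not isolated)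
Conditions: 4, tBu2Si(OTf)2 (1.05 equiv), 2,6-lutidine, CH2Cl2, 0 °C to rt; then 8, DMAP (cat.), 40 °C
Reagents that add atoms: di-tert-butylsilyl bis(trifluoromethanesulfonate), CC(C)(C)[Si](OS(=O)(=O)C(F)(F)F)(OS(=O)(=O)C(F)(F)F)C(C)(C)C
Why: Stepwise silyl ether formation: the hindered chelated 5-OH of 4 can displace only one triflate of the bis(triflate), and the remaining Si–OTf bond of 9 is then taken by the unhindered, more acidic 7-OH of 8, as in the known stepwise preparation of unsymmetrical dialkoxy- and diaryloxysilanes.

Step 4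
Reactants: 10 mixed bis(aryloxy)di-tert-butylsilane
Product: 11 silylene-bridged biflavone (dibenzo-1,3-dioxa-2-silepine; C6 of the genkwanin half bonded to C8 of the acacetin half)
Conditions: BDD anode, Pt cathode, undivided cell, Bu4NPF6 (0.1 M), HFIP/CH2Cl2 4:1, 5 mM, constant current 2 mA cm−2, 2.2 F mol−1, 20 °C
Reagents that add atoms: none
Why: Proposed new method: anodic one-electron oxidation of one of the two trioxygenated rings A of 10 (the most electron-rich rings, stabilised as radical cation by HFIP) should be followed by attack of the other ring A across the O–Si–O bridge, a second electron transfer and loss of two protons, so that C6–H of the genkwanin half and C8–H of the acacetin half become the biaryl bond while the cathode releases H2. The closest known reaction types are the anodic dehydrogenative phenol–arene and aryl ether couplings on BDD in HFIP and the template-directed ortho,ortho coupling of tethered phenols; the closure of di-tert-butylsilylene-bridged biaryls is known so far from ortho-halo precursors under palladium catalysis. The step closes the seven-membered dibenzo-1,3-dioxa-2-silepine ring by attack on a ring carbon whose C5=C6 bond lies inside the new ring, formally a 7-endo-trig closure. No stereocentre is formed and the biaryl axis arises as the racemate. The selectivity needed is cross over homo coupling and one CH of each ring: the tether at high dilution secures the cross coupling, the silylated O5 of the genkwanin half has C6 as its only free ortho carbon (C8 is para and out of reach), and on the acacetin half C8 should win over C6 because the 5-OMe methyl, pushed toward C6 by the peri C4 carbonyl, blocks that carbon, while C8 is para to this donor and is the usual site of electrophilic substitution of 5,7-dialkoxyflavones. Rings B, each with one oxygen only and conjugated with the pyranone carbonyl, should be oxidised later than rings A.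

Step 5
Reactants: 11 silylene-bridged biflavone
Product: 12 biflavone with free 5-OH (genkwanin half) and 7-OH (acacetin half), still carrying the 4'-O-benzyl and 5-O-methyl groups
Conditions: TBAF (2.5 equiv), AcOH (2.5 equiv), THF, 0 °C to rt
Reagents that add atoms: none
Why: Fluoride-mediated desilylation cleaves both aryl O–Si bonds of the cyclic silylene, and the acetic acid buffer keeps the phenoxides from opening the pyranone rings.

Step 6
Reactants: 12 protected biflavone
Product: 13 target biflavone
Conditions: BCl3 (6 equiv), C6HMe5 (6 equiv), CH2Cl2, −78 °C to 0 °C; then MeOH, aq. HCl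
Reagents that add atoms: none
Why: Lewis acid ether cleavage: BCl3 bound between the C4 carbonyl and the peri 5-OMe group removes this methyl selectively and, with pentamethylbenzene as trap for the benzyl cation, the benzyl ether, while the 7-OMe and 4'-OMe groups, which have no neighbouring carbonyl, should stay.

**Compound list**

1 | 1-(2,6-dihydroxy-4-methoxyphenyl)ethan-1-one | CC(=O)c1c(O)cc(OC)cc1O | starting material
2 | 4-(benzyloxy)benzoyl chloride | O=C(Cl)c1ccc(OCc2ccccc2)cc1 | starting material
3 | 1-[4-(benzyloxy)phenyl]-3-(2,6-dihydroxy-4-methoxyphenyl)propane-1,3-dione | COc1cc(O)c(C(=O)CC(=O)c2ccc(OCc3ccccc3)cc2)c(O)c1 | intermediate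
4 | 2-[4-(benzyloxy)phenyl]-5-hydroxy-7-methoxy-4H-chromen-4-one (4'-O-benzylgenkwanin) | COc1cc(O)c2c(=O)cc(-c3ccc(OCc4ccccc4)cc3)oc2c1 | intermediate
5 | 1-(2,4-dihydroxy-6-methoxyphenyl)ethan-1-one | CC(=O)c1c(O)cc(O)cc1OC | starting material
6 | 4-methoxybenzoyl chloride | COc1ccc(C(=O)Cl)cc1 | starting material
7 | 1-(2,4-dihydroxy-6-methoxyphenyl)-3-(4-methoxyphenyl)propane-1,3-dione | COc1ccc(C(=O)CC(=O)c2c(O)cc(O)cc2OC)cc1 | intermediate
8 | 7-hydroxy-5-methoxy-2-(4-methoxyphenyl)-4H-chromen-4-one (5-O-methylacacetin) | COc1ccc(-c2cc(=O)c3c(OC)cc(O)cc3o2)cc1 | intermediate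
9 | 5-O-[di-tert-butyl(trifluoromethanesulfonyloxy)silyl] ether of 4 | COc1cc(O[Si](OS(=O)(=O)C(F)(F)F)(C(C)(C)C)C(C)(C)C)c2c(=O)cc(-c3ccc(OCc4ccccc4)cc3)oc2c1 | intermediate
10 | di-tert-butylsilanediyl mixed bis(aryl ether), silicon on O5 of 4 and on O7 of 8 | COc1cc(O[Si](Oc2cc(OC)c3c(=O)cc(-c4ccc(OC)cc4)oc3c2)(C(C)(C)C)C(C)(C)C)c2c(=O)cc(-c3ccc(OCc4ccccc4)cc3)oc2c1 | intermediate
11 | silylene-bridged biflavone: dibenzo[d,f][1,3,2]dioxasilepine with Si(tBu)2 linking O5 of the genkwanin half and O7 of the acacetin half, biaryl bond C6–C8 | COc1cc2oc(-c3ccc(OCc4ccccc4)cc3)cc(=O)c2c5O[Si](C(C)(C)C)(C(C)(C)C)Oc6cc(OC)c7c(=O)cc(-c8ccc(OC)cc8)oc7c6-c15 | intermediate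
12 | 2-[4-(benzyloxy)phenyl]-5-hydroxy-6-[7-hydroxy-5-methoxy-2-(4-methoxyphenyl)-4-oxo-4H-chromen-8-yl]-7-methoxy-4H-chromen-4-one | COc1cc2oc(-c3ccc(OCc4ccccc4)cc3)cc(=O)c2c(O)c1-c1c(O)cc(OC)c2c(=O)cc(-c3ccc(OC)cc3)oc12 | intermediate
13 | 6-[5,7-dihydroxy-2-(4-methoxyphenyl)-4-oxo-4H-chromen-8-yl]-5-hydroxy-2-(4-hydroxyphenyl)-7-methoxy-4H-chromen-4-one | COc1ccc(-c2cc(=O)c3c(O)cc(O)c(-c4c(OC)cc5oc(-c6ccc(O)cc6)cc(=O)c5c4O)c3o2)cc1 | target

**Count and risks**

Total step count: 6. Longest linear sequence: 5 steps (step 1 or step 2, then steps 3 to 6).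

Steps most likely to fail:

1. Step 4. The radical cation may lose the silicon tether or be oxidised further before the ring closes, the closure may go to C6 of the acacetin half, or intermolecular coupling may compete. The fallback uses known chemistry, a palladium-catalysed intramolecular C–H arylation across the same tether. It sets out from 8 and comes back at 11. Iodination of 8 with NIS in DMF at 0 °C, ortho to the free 7-OH on the side not shielded by the 5-OMe group, should give 7-hydroxy-8-iodo-5-methoxy-2-(4-methoxyphenyl)-4H-chromen-4-one F1. Silylation of F1 with the silyl triflate 9, made from 4 as in the first half of step 3, should give the 8-iodo analogue of 10, F2. Treatment of F2 with Pd(OAc)2, PCy3·HBF4, Cs2CO3 and PivOH (cat.) in DMA at 110 °C should close the ring by oxidative addition into the C8–I bond, concerted metalation–deprotonation at C6–H of the genkwanin half (the only ortho C–H of the silylated O5) and reductive elimination, to give 11. The iodine fixes the site on the acacetin half.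

2. Step 3. Silylation of the chelated, hindered 5-OH may be incomplete, symmetric silanes may form, and the 5-O–Si bond may hydrolyse on work-up or chromatography. The fallback gives up the tether and joins the halves by Suzuki–Miyaura coupling. It sets out from 8 and 4 and comes back at 13. Benzylation of 8 (BnBr, K2CO3, acetone, reflux) should give 7-(benzyloxy)-5-methoxy-2-(4-methoxyphenyl)-4H-chromen-4-one F3. Iodination (I2, AgOAc, CH2Cl2) at C8, the usual site for 5,7-dialkoxyflavones, should give 7-(benzyloxy)-8-iodo-5-methoxy-2-(4-methoxyphenyl)-4H-chromen-4-one F4. Miyaura borylation (B2pin2, PdCl2(dppf), KOAc, dioxane, 90 °C) should give the 8-pinacolboronate F5. Iodination of 4 ortho to the chelated 5-OH (benzyltrimethylammonium dichloroiodate, CaCO3, CH2Cl2/MeOH) should give 2-[4-(benzyloxy)phenyl]-5-hydroxy-6-iodo-7-methoxy-4H-chromen-4-one F6. Coupling of F5 with F6 (Pd(OAc)2, SPhos, K3PO4, toluene/H2O, 100 °C) should give the dibenzyl methyl-protected biflavone F7. BCl3 with pentamethylbenzene, as in step 6, then removes both benzyl groups and the 5-O-methyl group to give 13.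

3. Step 6. The benzyl cation may alkylate the electron-rich rings A, or the 7-OMe and 4'-OMe groups may be lost on long exposure to the Lewis acid. The fallback separates the two deprotections. It sets out from 12 and comes back at 13. Hydrogenolysis (H2, Pd/C, THF/MeOH, rt) should give the debenzylated 5-O-methyl biflavone F8. AlCl3 in MeCN at 60 °C then cleaves only the peri 5-OMe group through its chelate with the C4 carbonyl, to give 13.

**Further compounds**

F1 | step 4 | 7-hydroxy-8-iodo-5-methoxy-2-(4-methoxyphenyl)-4H-chromen-4-one | COc1ccc(-c2cc(=O)c3c(OC)cc(O)c(I)c3o2)cc1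
F2 | step 4 | 8-iodo analogue of 10 (iodine at C8 of the acacetin half) | COc1cc(O[Si](Oc2cc(OC)c3c(=O)cc(-c4ccc(OC)cc4)oc3c2I)(C(C)(C)C)C(C)(C)C)c2c(=O)cc(-c3ccc(OCc4ccccc4)cc3)oc2c1
F3 | step 3 | 7-(benzyloxy)-5-methoxy-2-(4-methoxyphenyl)-4H-chromen-4-one | COc1ccc(-c2cc(=O)c3c(OC)cc(OCc4ccccc4)cc3o2)cc1
F4 | step 3 | 7-(benzyloxy)-8-iodo-5-methoxy-2-(4-methoxyphenyl)-4H-chromen-4-one | COc1ccc(-c2cc(=O)c3c(OC)cc(OCc4ccccc4)c(I)c3o2)cc1
F5 | step 3 | 7-(benzyloxy)-5-methoxy-2-(4-methoxyphenyl)-8-(4,4,5,5-tetramethyl-1,3,2-dioxaborolan-2-yl)-4H-chromen-4-one | COc1ccc(-c2cc(=O)c3c(OC)cc(OCc4ccccc4)c(B5OC(C)(C)C(C)(C)O5)c3o2)cc1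
F6 | step 3 | 2-[4-(benzyloxy)phenyl]-5-hydroxy-6-iodo-7-methoxy-4H-chromen-4-one | COc1cc2oc(-c3ccc(OCc4ccccc4)cc3)cc(=O)c2c(O)c1I
F7 | step 3 | 6-[7-(benzyloxy)-5-methoxy-2-(4-methoxyphenyl)-4-oxo-4H-chromen-8-yl]-2-[4-(benzyloxy)phenyl]-5-hydroxy-7-methoxy-4H-chromen-4-one | COc1cc2oc(-c3ccc(OCc4ccccc4)cc3)cc(=O)c2c(O)c1-c1c(OCc2ccccc2)cc(OC)c2c(=O)cc(-c3ccc(OC)cc3)oc12
F8 | step 6 | 5-hydroxy-6-[7-hydroxy-5-methoxy-2-(4-methoxyphenyl)-4-oxo-4H-chromen-8-yl]-2-(4-hydroxyphenyl)-7-methoxy-4H-chromen-4-one | COc1ccc(-c2cc(=O)c3c(OC)cc(O)c(-c4c(OC)cc5oc(-c6ccc(O)cc6)cc(=O)c5c4O)c3o2)cc1
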